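**Strategy.** The route rests on reading the five-membered carbocycle of the target (ring carbons bearing CO2Me, CH2CH2OH, the cycloheptenone C=O, the quaternary carbon and the enol carbon) together with the ester carbon as one benzene ring. In the key step an ortho-quinone diazide, in which the future ester carbon is the ring C=O and the future C–CO2Me carbon carries N2, undergoes photo-Wolff ring contraction in methanol: the carbonyl carbon is extruded as the methyl ester and the hydroxyfulvene appears in one operation. Its precursor is the benzo analogue of the target, a hexasubstituted o-aminophenol built by nitro-Michael, imine and Friedel–Crafts chemistry.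

Key step: step 16

Remark: the target is drawn as the chelated 6-hydroxyfulvene tautomer of a 2-acylcyclopentadiene-1-carboxylate, and the ketene–methanol adduct is assumed to settle in this tautomer. In step 2 the catalyst antipode that gives Re-face attack on the nitroalkene (4S) is the one used.

**Step 1**
Reactants: 1 tert-butyl 4-oxobutanoate
Product: 3 tert-butyl (E)-5-nitropent-4-enoate, via nitro alcohol 2 (not isolated)
Conditions: MeNO2 (5 equiv), tetramethylguanidine (10 mol%), THF, 0 °C; then MsCl, Et3N, CH2Cl2, −20 → 0 °C
Reagents that add atoms: nitromethane, C[N+](=O)[O-]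
Why: Henry addition followed by mesylation and E1cB elimination should give the conjugated (E)-nitroalkene, the more stable isomer.

**Step 2**
Reactants: 3 tert-butyl (E)-5-nitropent-4-enoate; 4 1-(3-methoxyphenyl)propan-2-one
Product: 5 tert-butyl (4S)-5-(3-methoxyphenyl)-4-(nitromethyl)-6-oxoheptanoate (C5 epimers)
Conditions: chiral primary amine–thiourea catalyst [(1R,2R)-2-aminocyclohexyl thiourea of an L-tert-leucine amide, or its antipode] (10 mol%), PhCO2H (10 mol%), toluene, rt
Reagents that add atoms: none
Why: Enamine-catalysed asymmetric Michael addition of a ketone to a nitroalkene: the conjugated benzylic enamine adds to the Re face of the thiourea-bound nitroalkene and so sets C4 (S), while the epimerisable C5 is reset in step 4.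

**Step 3**
Reactants: 5 tert-butyl (4S)-5-(3-methoxyphenyl)-4-(nitromethyl)-6-oxoheptanoate
Product: 7 tert-butyl 3-[(3S)-4-(3-methoxyphenyl)-5-methyl-3,4-dihydro-2H-pyrrol-3-yl]propanoate (C4 epimers), via amino ketone 6 (not isolated)
Conditions: Fe powder, AcOH, EtOH, 60 °C; NaHCO3 work-up
Reagents that add atoms: none
Why: Nitro reduction gives the γ-amino ketone, which should condense at once to the five-membered cyclic ketimine (reductive cyclisation of a γ-nitro ketone); the tert-butyl ester resists lactamisation.

**Step 4**
Reactants: 7 tert-butyl 3-[(3S)-4-(3-methoxyphenyl)-5-methyl-3,4-dihydro-2H-pyrrol-3-yl]propanoate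
Product: 8 tert-butyl 3-[(3S,4S)-4-(3-methoxyphenyl)-4,5-dimethyl-3,4-dihydro-2H-pyrrol-3-yl]propanoate
Conditions: KHMDS (1.05 equiv), THF, −78 → −40 °C; MeI, −78 °C
Reagents that add atoms: iodomethane, CI
Why: C-alkylation of the benzylic 1-azaallyl anion (metalloenamine alkylation): MeI enters anti to the C3 side chain, so both C4 epimers converge on the quaternary centre with aryl cis to the chain.

**Step 5**
Reactants: 9 methyl pyruvate; 10 tert-butyl (triphenylphosphoranylidene)acetate
Product: 11 4-tert-butyl 1-methyl (E)-2-methylbut-2-enedioate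
Conditions: toluene, 80 °C
Reagents that add atoms: none
Why: Wittig olefination of the keto group by a stabilised ylide; the alkene geometry does not matter because both alkene carbons later become epimerisable sp3 centres.

**Step 6**
Reactants: 8 tert-butyl 3-[(3S,4S)-4-(3-methoxyphenyl)-4,5-dimethyl-3,4-dihydro-2H-pyrrol-3-yl]propanoate; 11 4-tert-butyl 1-methyl (E)-2-methylbut-2-enedioate
Product: 12 imine diester (Michael adduct at the C5 methyl group)
Conditions: 11 (1.1 equiv), toluene, 80 °C, sealed tube
Reagents that add atoms: none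
Why: Michael addition of the NH-enamine tautomer of the ketimine (aza-ene-type addition of ketimines to acrylate- and fumarate-type acceptors): only the C5 methyl group can form the enamine, and it should attack the unsubstituted alkene carbon, β to the methyl ester.

**Step 7**
Reactants: 12 imine diester
Product: 14 tert-butyl (1S,2S,6S,7R,8aR)-2-(3-tert-butoxy-3-oxopropyl)-1-(3-methoxyphenyl)-1,6-dimethyl-5-oxooctahydroindolizine-7-carboxylate, via amino diester 13 (not isolated)
Conditions: NaBH4, MeOH, −20 → 0 °C; then NaOMe (0.5 equiv), MeOH, 60 °C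
Reagents that add atoms: none
Why: Hydride should add to C=N from the face opposite the aryl group and the C4 chain (new C–H cis to the quaternary methyl), after which the amine closes the δ-lactam on the methyl ester (tert-butyl esters inert) while NaOMe equilibrates the ester α-centres, funnelling the mixture into the all-equatorial lactam (6-Me trans to 7-CO2tBu, 7-CO2tBu cis to the C8a–C1 bond).

**Step 8**
Reactants: 14 bicyclic lactam diester
Product: 15 tert-butyl (1S,2S,6S,7R,8aR)-2-(3-tert-butoxy-3-oxopropyl)-1-(3-methoxyphenyl)-1,6-dimethyloctahydroindolizine-7-carboxylate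
Conditions: BH3·THF, THF, 0 → 50 °C; then MeOH, 65 °C
Reagents that add atoms: none
Why: Borane reduction of a tertiary lactam to the amine, chemoselective over tert-butyl esters; no stereocentre is touched.

**Step 9**
Reactants: 15 indolizidine di-tert-butyl ester
Product: 18 methoxy diketone (benzo analogue of the target skeleton), via diacid 16 (not isolated), via keto acid 17 (not isolated)
Conditions: polyphosphoric acid, 110 °C
Reagents that add atoms: none
Why: Acidolysis of both tert-butyl esters and two intramolecular Friedel–Crafts acylations: the flexible chain acid should close first, para to OMe (benzosuberone ring), and the C7 acid then takes the remaining ortho position next to OMe from the conformer with C7–CO and C8a–C1 syn-axial, which the ammonium ion can reach because N–H exchange is possible in hot PPA.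

**Step 10**
Reactants: 18 methoxy diketone
Product: 20 hydroxyethyl methoxy diketone, via silane 19 (not isolated)
Conditions: RuH2(CO)(PPh3)3 (10 mol%), CH2=CHSi(OEt)3 (3 equiv), toluene, 135 °C; then 30% H2O2, KF, KHCO3, THF/MeOH, rt; aq. NaHSO3
Reagents that add atoms: triethoxy(vinyl)silane, C=C[Si](OCC)(OCC)OCC; hydrogen peroxide, OO
Why: Murai ketone-directed ortho C–H alkylation (the benzosuberone C=O has one free ortho C–H, the bridged ketone none) followed by Tamao oxidation of the C–Si bond; the phenol is still a methyl ether, so no Dakin-type oxidation can occur.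

**Step 11**
Reactants: 20 hydroxyethyl methoxy diketone
Product: 21 acetate of 20
Conditions: Ac2O, pyridine, DMAP (cat.), CH2Cl2, 0 °C → rt
Reagents that add atoms: acetic anhydride, CC(=O)OC(C)=O
Why: Acetylation of the only hydroxyl group masks it so that it cannot trap the ketene in step 16.

**Step 12**
Reactants: 21 acetate
Product: 22 phenol (OMe → OH)
Conditions: BCl3 (3 equiv), CH2Cl2, −78 → 0 °C
Reagents that add atoms: none
Why: Chelation-assisted cleavage of an aryl methyl ether ortho to a ketone by BCl3; the acetate should survive at this temperature.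

**Step 13**
Reactants: 22 phenol
Product: 23 ortho-nitrophenol
Conditions: HNO3 (65%, 1.2 equiv), AcOH, 10 °C
Reagents that add atoms: nitric acid, O[N+](=O)[O-]
Why: Electrophilic nitration of the phenol at the only unsubstituted ring position, which is ortho to OH and meta to both acyl groups; the amine is protected as its salt.

**Step 14**
Reactants: 23 ortho-nitrophenol
Product: 24 ortho-aminophenol
Conditions: Na2S2O4, NaHCO3, THF/H2O, rt
Reagents that add atoms: none
Why: Dithionite reduces the nitro group and leaves the aryl ketones and the acetate alone.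

**Step 15**
Reactants: 24 ortho-aminophenol
Product: 26 ortho-quinone diazide (2-diazocyclohexa-3,5-dienone), via diazonium chloride 25 (not isolated)
Conditions: NaNO2, 1 M HCl, THF/H2O, 0 °C; then NaHCO3 to pH 7, dark
Reagents that add atoms: sodium nitrite, [Na+].[O-]N=O
Why: Diazotisation of an o-aminophenol; loss of the phenolic proton gives the neutral diazo oxide.

**Step 16**
Reactants: 26 ortho-quinone diazide
Product: 29 target, via ketene 27 (not isolated), via acetate ester 28 (not isolated)
Conditions: hν (365 nm LED), MeOH, 20 °C; then K2CO3 (0.5 equiv), 0 °C; pH 7 buffer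
Reagents that add atoms: methanol, CO
Why: Excitation of the 2-diazocyclohexadienone expels N2 with a concerted 1,2-shift of the ring carbon that carries the bridged ketone from the ring C=O carbon to the diazo carbon (photo-Wolff rearrangement), giving the cyclopentadienylidene ketene 27, which methanol captures as the methyl ester 28. The closest known reaction is the Süs ring contraction of o-quinone diazides to cyclopentadiene- or indenecarboxylic acids. No ring is closed by cyclisation: the five-membered ring arises from the six-membered one by extrusion of the carbonyl carbon, which becomes the exocyclic ester carbon. No stereocentre is formed, the five existing ones are remote from the chromophore, and the adduct should tautomerise to the chelated hydroxyfulvene (enol on the bridged ketone, hydrogen-bonded to the ester). The step needs the Wolff shift to outrun O–H insertion of the carbene and the ketene to be trapped by methanol only: the s-cis-locked cyclic diazoketone should secure the first and the acetate on the hydroxyethyl arm the second. K2CO3 in the same methanol then removes the acetate, the anionic fulvenolate protecting the ester from lactonisation.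

**Compound list**

1 | tert-butyl 4-oxobutanoate | CC(C)(C)OC(=O)CCC=O | starting material
2 | tert-butyl 4-hydroxy-5-nitropentanoate (racemic nitro alcohol) | CC(C)(C)OC(=O)CCC(O)C[N+](=O)[O-] | intermediate
3 | tert-butyl (E)-5-nitropent-4-enoate | CC(C)(C)OC(=O)CC/C=C/[N+](=O)[O-] | intermediate
4 | 1-(3-methoxyphenyl)propan-2-one | COc1cccc(CC(C)=O)c1 | starting material
5 | tert-butyl (4S)-5-(3-methoxyphenyl)-4-(nitromethyl)-6-oxoheptanoate (both C5 epimers) | CC(C)(C)OC(=O)CC[C@H](C[N+](=O)[O-])C(C(C)=O)c1cccc(OC)c1 | intermediate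
6 | tert-butyl (4S)-4-(aminomethyl)-5-(3-methoxyphenyl)-6-oxoheptanoate (amino ketone) | CC(C)(C)OC(=O)CC[C@H](CN)C(C(C)=O)c1cccc(OC)c1 | intermediate
7 | tert-butyl 3-[(3S)-4-(3-methoxyphenyl)-5-methyl-3,4-dihydro-2H-pyrrol-3-yl]propanoate (both C4 epimers) | CC1=NC[C@@H](CCC(=O)OC(C)(C)C)C1c1cccc(OC)c1 | intermediate
8 | tert-butyl 3-[(3S,4S)-4-(3-methoxyphenyl)-4,5-dimethyl-3,4-dihydro-2H-pyrrol-3-yl]propanoate (aryl cis to the side chain) | CC1=NC[C@@H](CCC(=O)OC(C)(C)C)[C@@]1(C)c1cccc(OC)c1 | intermediate
9 | methyl pyruvate | COC(=O)C(C)=O | starting material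
10 | tert-butyl (triphenylphosphoranylidene)acetate | CC(C)(C)OC(=O)C=P(c1ccccc1)(c1ccccc1)c1ccccc1 | starting material
11 | 4-tert-butyl 1-methyl (E)-2-methylbut-2-enedioate | COC(=O)/C(C)=C/C(=O)OC(C)(C)C | intermediate
12 | imine diester: 4-tert-butyl 1-methyl 2-methyl-3-{[(3S,4S)-3-(3-tert-butoxy-3-oxopropyl)-4-(3-methoxyphenyl)-4-methyl-3,4-dihydro-2H-pyrrol-5-yl]methyl}butanedioate (epimers at both succinate carbons) | COC(=O)C(C)C(CC1=NC[C@@H](CCC(=O)OC(C)(C)C)[C@@]1(C)c1cccc(OC)c1)C(=O)OC(C)(C)C | intermediate
13 | amino diester: the (2R,3S,4S)-pyrrolidine obtained from 12 (ring C2–H cis to the C3 methyl; succinate carbons epimeric) | COC(=O)C(C)C(C[C@H]1NC[C@@H](CCC(=O)OC(C)(C)C)[C@@]1(C)c1cccc(OC)c1)C(=O)OC(C)(C)C | intermediate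
14 | tert-butyl (1S,2S,6S,7R,8aR)-2-(3-tert-butoxy-3-oxopropyl)-1-(3-methoxyphenyl)-1,6-dimethyl-5-oxooctahydroindolizine-7-carboxylate | O=C1[C@@H](C)[C@H](C(=O)OC(C)(C)C)C[C@H]2N1C[C@@H](CCC(=O)OC(C)(C)C)[C@@]2(C)c1cccc(OC)c1 | intermediate
15 | tert-butyl (1S,2S,6S,7R,8aR)-2-(3-tert-butoxy-3-oxopropyl)-1-(3-methoxyphenyl)-1,6-dimethyloctahydroindolizine-7-carboxylate | C[C@@H]1CN2C[C@@H](CCC(=O)OC(C)(C)C)[C@@](C)(c3cccc(OC)c3)[C@H]2C[C@H]1C(=O)OC(C)(C)C | intermediate
16 | (1S,2S,6S,7R,8aR)-2-(2-carboxyethyl)-1-(3-methoxyphenyl)-1,6-dimethyloctahydroindolizine-7-carboxylic acid | C[C@@H]1CN2C[C@@H](CCC(=O)O)[C@@](C)(c3cccc(OC)c3)[C@H]2C[C@H]1C(=O)O | intermediate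
17 | keto acid: methoxybenzosuberone ring closed from the C2 chain para to OMe, C7 carboxylic acid free, stereocentres as in 16 | C[C@@H]1CN2C[C@H]3CCC(=O)c4ccc(OC)cc4[C@@]3(C)[C@H]2C[C@H]1C(=O)O | intermediate
18 | methoxy diketone: benzo analogue of the target skeleton, anisole ring fused to both seven-membered ketone rings, OMe ortho to the bridged C=O, two aromatic CH left, stereocentres as in 29 | COc1ccc2c3c1C(=O)[C@@H]1C[C@H]4N(C[C@@H](CCC2=O)[C@@]34C)C[C@H]1C | intermediate
19 | 18 carrying CH2CH2Si(OEt)3 ortho to the benzosuberone C=O | COc1cc(CC[Si](OCC)(OCC)OCC)c2c3c1C(=O)[C@@H]1C[C@H]4N(C[C@@H](CCC2=O)[C@@]34C)C[C@H]1C | intermediate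
20 | hydroxyethyl methoxy diketone (CH2CH2OH in place of the silyl arm) | COc1cc(CCO)c2c3c1C(=O)[C@@H]1C[C@H]4N(C[C@@H](CCC2=O)[C@@]34C)C[C@H]1C | intermediate
21 | acetate of 20 | COc1cc(CCOC(C)=O)c2c3c1C(=O)[C@@H]1C[C@H]4N(C[C@@H](CCC2=O)[C@@]34C)C[C@H]1C | intermediate
22 | phenol (OH ortho to the bridged C=O), acetate retained | Oc1cc(CCOC(C)=O)c2c3c1C(=O)[C@@H]1C[C@H]4N(C[C@@H](CCC2=O)[C@@]34C)C[C@H]1C | intermediate
23 | ortho-nitrophenol (NO2 between OH and the acetoxyethyl arm) | Oc1c([N+](=O)[O-])c(CCOC(C)=O)c2c3c1C(=O)[C@@H]1C[C@H]4N(C[C@@H](CCC2=O)[C@@]34C)C[C@H]1C | intermediate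
24 | ortho-aminophenol | Oc1c(N)c(CCOC(C)=O)c2c3c1C(=O)[C@@H]1C[C@H]4N(C[C@@H](CCC2=O)[C@@]34C)C[C@H]1C | intermediate
25 | arenediazonium chloride of 24 | Oc1c([N+]#N)c(CCOC(C)=O)c2c3c1C(=O)[C@@H]1C[C@H]4N(C[C@@H](CCC2=O)[C@@]34C)C[C@H]1C.[Cl-] | intermediate
26 | ortho-quinone diazide: ring C=O flanked by the diazo carbon and the carbon bearing the bridged ketone | O=C1C(=[N+]=[N-])C(CCOC(C)=O)=C2C3=C1C(=O)[C@@H]1C[C@H]4N(C[C@@H](CCC2=O)[C@@]34C)C[C@H]1C | intermediate
27 | cyclopentadienylidene ketene (fulven-6-one) from ring contraction | O=C=C1C(CCOC(C)=O)=C2C3=C1C(=O)[C@@H]1C[C@H]4N(C[C@@H](CCC2=O)[C@@]34C)C[C@H]1C | intermediate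
28 | O-acetate of the target (methyl ester, hydroxyfulvene tautomer) | COC(=O)C1=C(CCOC(C)=O)C2=C3C1=C(O)[C@@H]1C[C@H]4N(C[C@@H](CCC2=O)[C@@]34C)C[C@H]1C | intermediate
29 | target | COC(=O)C1=C(CCO)C2=C3C1=C(O)[C@@H]1C[C@H]4N(C[C@@H](CCC2=O)[C@@]34C)C[C@H]1C | target

**Totals.** 16 steps in all; longest linear sequence 15 steps (steps 1–4 and 6–16; step 5 is a one-step branch).

**Steps most likely to fail**

1. Step 9. The second acylation may stall: the ring is deactivated by the first ketone, the attacked carbon lies between OMe and the quaternary centre, and the ammonium ion may stay in the trans-fused form that cannot bring the C7 acylium to the arene. Fallback, from 15 back to 18: TFAA/TFA (0 °C → rt) cleaves the tert-butyl esters and closes only the benzosuberone ring, so keto acid 17 is isolated. BBr3 (CH2Cl2, −78 → 0 °C) frees the phenol to give the phenol keto acid F1. Its acid chloride ((COCl)2, cat. DMF) is then delivered to the only reachable ortho position by BCl3 in refluxing 1,2-dichloroethane (boron-phenoxide-templated ortho-acylation of a phenol), giving the phenol diketone F2. TMSCHN2 in MeOH/toluene re-forms the methyl ether, and the route is rejoined at 18.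

2. Step 7. Hydride addition to the monocyclic ketimine may show poor facial selectivity, or lactamisation may outrun epimerisation so that C6/C7 epimers are carried forward. Fallback, from 12 back to 14: heating 12 in toluene at 110 °C with catalytic pivalic acid completes the aza-annulation (N-acylation by the methyl ester) to the bicyclic enamide lactam F3. Hydrogenation (H2, Pd/C, EtOAc) adds cis to the C8=C8a enamide from the face away from the aryl group, and t-BuOK/t-BuOH then equilibrates C6 and C7 to the all-equatorial lactam 14.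

3. Step 16. The carbene may undergo O–H insertion or reduction instead of the Wolff shift, or the ketene may be lost to side reactions before methanol captures it. Fallback, from 26 back to 29: K2CO3/MeOH in the dark removes the acetate to give the hydroxy quinone diazide F4. Irradiation (365 nm) in dry MeCN lets the pendant hydroxyl group capture the ketene intramolecularly, giving the δ-lactone F5, and NaOMe/MeOH opens the lactone to 29.

**Further compounds**

F1 | step 9 | phenol keto acid (17 with OH in place of OMe) | C[C@@H]1CN2C[C@H]3CCC(=O)c4ccc(O)cc4[C@@]3(C)[C@H]2C[C@H]1C(=O)O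
F2 | step 9 | phenol diketone (18 with OH in place of OMe) | Oc1ccc2c3c1C(=O)[C@@H]1C[C@H]4N(C[C@@H](CCC2=O)[C@@]34C)C[C@H]1C
F3 | step 7 | bicyclic enamide lactam (C8=C8a unsaturated analogue of 14, C6/C7 epimers) | O=C1C(C)C(C(=O)OC(C)(C)C)C=C2N1C[C@@H](CCC(=O)OC(C)(C)C)[C@@]2(C)c1cccc(OC)c1
F4 | step 16 | hydroxy quinone diazide (26 without the acetyl group) | O=C1C(=[N+]=[N-])C(CCO)=C2C3=C1C(=O)[C@@H]1C[C@H]4N(C[C@@H](CCC2=O)[C@@]34C)C[C@H]1C
F5 | step 16 | δ-lactone from intramolecular ketene capture (hydroxyfulvene tautomer) | O=C5OCCC6=C5C(=C(O)[C@@H]1C[C@H]4N(C[C@@H](CCC2=O)[C@@]34C)C[C@H]1C)C3=C62
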